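## Analysis of the target

The target is a trans-3,4-dibenzyl-γ-butyrolactone. The lactone is numbered O1, C2 (carbonyl), C3, C4, C5; C7 is the benzylic CH2 on C4 and carries ring A (3-hydroxy-4-methoxyphenyl), and C7' is the benzylic CH2 on C3 and carries ring B (4-hydroxy-3-methoxyphenyl). Both stereocentres are R and the two arms are trans. C3 is α to the carbonyl and can be equilibrated, and trans is the more stable arrangement, so C3 can be left to thermodynamics. C4 cannot be corrected once made and is the centre that needs absolute control. This is hard because C4 is a CH flanked by three sp3 carbons of similar size (C5, C7, C3), and because rings A and B are regioisomers, so each arm must be brought in separately. The sensitive groups are the two phenols, masked as benzyl ethers until the end, and the lactone, which does not tolerate hard nucleophiles. The strategy rests on C5, an unsubstituted OCH2 on the C4 stereocentre: C5 and O1 can come from formaldehyde, while C2, C3 and C4 come from a 2-alkoxycarbonyl allylboronate whose ester carbon becomes C2 and whose allylic transposition leaves an exocyclic methylene on C3 as the handle for ring B.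

## Retrosynthetic reasoning

**19 from 18.** The two phenolic O–H bonds are traced back to benzyl ethers. The phenols must be covered through organometallic and basic steps, and both ethers fall in one neutral hydrogenolysis that does not touch C3 or C4.

**18 from 17, and 17 from 12 and 15.** The C7'–aryl bond to ring B is cut. Cutting C3–C7' instead would call for enolate alkylation with a labile, electron-rich benzylic halide. Cutting at the ring B ipso carbon uses the methylene of 12 as a Michael acceptor and the stable aryl Grignard reagent 15. C3 forms without control (17) and is then equilibrated to the trans isomer 18, so the forward sequence only has to leave C4 alone.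

**12 from 9 and 10.** C4–C5 and O1–C2 are cut. C5 is the only ring carbon without a carbon substituent, so removing it as formaldehyde (10) opens the ring to the acyclic allylboronate 9, in which C4 is trigonal. One step then forms a C–C bond, the ring and the stereocentre. The forward reaction must deliver C5 to one face of the γ-carbon of 9.

**9 from 6 and 7.** The bond between the future C3 and the future C7' is cut, and a hydrogen is removed from the future C4, which leads back to ynoate 6 and the iodomethyl boronate 7. The forward reaction (syn hydrometalation, then C-alkylation) must give one alkene geometry, because the geometry decides which face of C4 is presented in the key step.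

**6 from 4 and 5.** The C7–C(sp) bond is cut. The benzylic bromide 4 and methyl propiolate (5) are joined through a copper acetylide, which avoids strongly basic conditions on the doubly activated CH2.

**4 from 3, 2 and 1.** Functional group changes only: bromide from alcohol 3, alcohol from aldehyde 2, benzyl ether from isovanillin (1).

**15 from 14 and 13.** Magnesium insertion into aryl bromide 14, which is the benzyl ether of the bromophenol 13.

## Alternatives that were turned down

**Alternative 1:** Temporary cyclopropane.
- **Disconnection:** C3–C4 together with a temporary C3–C7 bond; the lactone is seen as the ring-opened form of a cyclopropane-fused lactone.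
- **Forward key step:** the (Z)-allylic diazoacetate A1, (Z)-3-[4-methoxy-3-(triisopropylsilyloxy)phenyl]prop-2-en-1-yl diazoacetate, is decomposed by Rh2(MEPY)4 (dirhodium tetrakis[methyl 2-oxopyrrolidine-5-carboxylate], divalent rhodium). The carbene carbon (C3) adds to the tethered cis alkene and gives the bicycle A2, (1S,5R,6S)-6-[4-methoxy-3-(triisopropylsilyloxy)phenyl]-3-oxabicyclo[3.1.0]hexan-2-one (6-endo aryl). Hydrogenolysis of the C3–C7 bond would give the monobenzyl lactone A3, (R)-4-[4-methoxy-3-(triisopropylsilyloxy)benzyl]dihydrofuran-2(3H)-one, and enolate alkylation would add the ring B arm trans.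
- **For it:** intramolecular cyclopropanation of cis-disubstituted allylic diazoacetates by chiral dirhodium carboxamidates is an established, highly enantioselective reaction type. On certainty of the configuration at C4 this route is stronger than the chosen one.
- **Against it:**
  - The three-membered ring is built only to be cut, and two of its three stereocentres (C3, C7) are erased.
  - The cis alkene needs an alkyne semi-reduction, and a diazo ester must be made and handled.
  - The ring opening must choose C3–C7 over C4–C7. Both bonds are benzylic; cleaving C4–C7 would put the ring A arm on C3, a constitutional error that no later step repairs.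
  - Hydrogenolysis in mid-route excludes benzyl ethers, so a silyl ether and a separate deprotection are needed.
  - Ring B still enters as a labile benzylic bromide.
  - The length is about the same or slightly greater.
- **Comparison:** the chosen strategy gives up the precedent for the enantioselective step. In return its key step delivers the whole lactone, the C4 centre and the C3 handle from an acyclic boronate and a one-carbon feedstock, with no diazo compound, and ring B enters as the stable Grignard reagent 15.

**Alternative 2:** Hydroxyl-directed hydroformylation.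
- **Disconnection:** C2–C3 and O1–C2; the carbonyl carbon is CO.
- **Forward key step:** the homoallylic alcohol A4, (R,E)-2-[3-(benzyloxy)-4-methoxybenzyl]-4-[4-(benzyloxy)-3-methoxyphenyl]but-3-en-1-ol, reacts with CO and H2 under Rh(acac)(CO)2 (monovalent rhodium) and a phosphinite ligand that binds the hydroxyl reversibly. The formyl group goes to the alkene carbon nearer the hydroxyl (C3), and the hydroxy aldehyde closes to the lactol A5, (3R,4R)-3-[4-(benzyloxy)-3-methoxybenzyl]-4-[3-(benzyloxy)-4-methoxybenzyl]tetrahydrofuran-2-ol (anomers). Oxidation and debenzylation follow.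
- **For it:** C2 comes from the cheapest C1 unit, the end game is three steps, and C3 is created relative to the existing C4 centre in the same step. If delivery is trans, no epimerisation step is needed, and on that point it is stronger than the chosen route.
- **Against it:**
  - The alkene of A4 is a styrene, whose inherent preference is formylation at the benzylic carbon C7', so the directing effect must override an electronic bias.
  - The C4–H is allylic, and a rhodium hydride can move the double bond to C3–C4 and erase the only stereocentre present.
  - The selectivity at C3 rests on substrate control in a flexible acyclic system.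
  - A4 already carries C4, which must first be made enantioselectively by a separate sequence, so the hard problem is moved into the precursor rather than solved.
  - Pressure equipment and a non-commercial ligand are needed.
- **Comparison:** the chosen route creates C4 in the key step from the achiral precursor 9, reached in five steps, and pays with one extra step (step 10) for leaving C3 to thermodynamics.

**Alternative 3:** Matteson assembly.
- **Disconnection:** C4–C5 and C4–C7; C4 is the carbon of dichloromethane inserted into a C–B bond.
- **Forward key step:** the boronate A6, (4R,5R)-2-[(benzyloxy)methyl]-4,5-dicyclohexyl-1,3,2-dioxaborolane, is homologated with LiCHCl2 and ZnCl2 (Matteson homologation). The chloride of the resulting α-chloro boronate is displaced with inversion by the benzylic Grignard reagent A7, [3-(benzyloxy)-4-methoxybenzyl]magnesium chloride, giving A8, (4R,5R)-2-[(2S)-1-(benzyloxy)-3-[3-(benzyloxy)-4-methoxyphenyl]propan-2-yl]-4,5-dicyclohexyl-1,3,2-dioxaborolane. Two further homologations (C3 with its arm, then C2), oxidation, debenzylation and lactonisation would finish.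
- **For it:** the diastereoselection of this homologation is high, reagent-controlled and predictable. On stereochemical reliability it is clearly stronger than step 6 of the chosen route.
- **Against it:**
  - The key step closes no ring, and the route is linear and iterative: three cryogenic homologations, each with stoichiometric organolithium, and a stoichiometric chiral diol.
  - Two benzylic Grignard reagents of electron-rich arenes are needed, and these tend to homocouple.
  - A8 has oxygen β to boron, and its ate complexes can eliminate.
  - One director sets successive centres in the same sense, which for this chain corresponds to the cis lactone. The diol would have to be exchanged for its antipode between insertions, or C3 epimerised afterwards as in the chosen route.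
  - The count is about twelve steps.
- **Comparison:** the chosen strategy offers convergence, catalytic chirality and ring formation in the step that sets C4.

Key step: step 6

Assumption: the sense of induction in step 6 is extrapolated, not known. The (R)-acid is written because the same chair that this acid favours with (E)-crotyl pinacol boronates would give (R) at C4; if a trial favours the (S)-lactone, the (S)-acid is used instead.

## Route

Step 1
Reactants: 1 isovanillin
Product: 2 3-(benzyloxy)-4-methoxybenzaldehyde
Conditions: BnBr, K2CO3, DMF, rt
Reagents that add atoms: benzyl bromide, BrCc1ccccc1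
Why: Williamson ether synthesis; the phenoxide is the only nucleophile and the aldehyde is inert to carbonate.

Step 2
Reactants: 2 3-(benzyloxy)-4-methoxybenzaldehyde
Product: 3 [3-(benzyloxy)-4-methoxyphenyl]methanol
Conditions: NaBH4, MeOH, 0 °C
Reagents that add atoms: none
Why: Borohydride reduction of an aryl aldehyde; the benzyl and methyl ethers are inert.

Step 3
Reactants: 3 [3-(benzyloxy)-4-methoxyphenyl]methanol
Product: 4 2-(benzyloxy)-4-(bromomethyl)-1-methoxybenzene
Conditions: PBr3, Et2O, 0 °C
Reagents that add atoms: phosphorus tribromide, BrP(Br)Br
Why: Bromination of a benzylic alcohol through its phosphite ester; the electron-rich bromide is used at once without storage.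

Step 4
Reactants: 4 2-(benzyloxy)-4-(bromomethyl)-1-methoxybenzene; 5 methyl propiolate
Product: 6 methyl 4-[3-(benzyloxy)-4-methoxyphenyl]but-2-ynoate
Conditions: CuI (20 mol%), K2CO3, n-Bu4NI, MeCN, 40 °C
Reagents that add atoms: none
Why: Copper-catalysed alkynylation of a benzylic halide through the copper acetylide, a known coupling for propiolates; the mild carbonate base should limit propargyl-to-allenyl isomerisation of the product.

Step 5
Reactants: 6 methyl 4-[3-(benzyloxy)-4-methoxyphenyl]but-2-ynoate; 7 2-(iodomethyl)-4,4,5,5-tetramethyl-1,3,2-dioxaborolane
Product: 9 methyl (Z)-4-[3-(benzyloxy)-4-methoxyphenyl]-2-[(4,4,5,5-tetramethyl-1,3,2-dioxaborolan-2-yl)methyl]but-2-enoate, via alpha-alumino enoate 8 (not isolated)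
Conditions: i-Bu2AlH (DIBAL-H), HMPA, THF, 0 °C; then 7, 0 °C to rt
Reagents that add atoms: none
Why: Conjugate hydroalumination of an ynoate by the i-Bu2AlH–HMPA complex adds H to C3 and aluminium to C2 in a syn sense; C-alkylation of 8 by the activated iodide 7 with retention leaves CH2Ar cis to the ester and trans to CH2B (Z), a known route to 2-alkoxycarbonyl allylboronates.

Step 6
Reactants: 9 methyl (Z)-4-[3-(benzyloxy)-4-methoxyphenyl]-2-[(4,4,5,5-tetramethyl-1,3,2-dioxaborolan-2-yl)methyl]but-2-enoate; 10 formaldehyde
Product: 12 (R)-4-[3-(benzyloxy)-4-methoxybenzyl]-3-methylenedihydrofuran-2(3H)-one, via O-boryl hydroxy ester 11 (not isolated)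
Conditions: CH2O (gas from cracked paraformaldehyde, excess), (R)-TRIP [(R)-3,3'-bis(2,4,6-triisopropylphenyl)-1,1'-binaphthyl-2,2'-diyl hydrogen phosphate] (10 mol%), toluene, −40 °C to rt; then p-TsOH·H2O (cat.), rt
Reagents that add atoms: none
Why: Proposed new method: the boron of 9 binds the oxygen of 10 and the C–C bond forms through a closed six-membered chair with allylic transposition, so the γ-carbon becomes C4, formaldehyde becomes C5 and the CH2B carbon becomes the exocyclic methylene on C3; the closest known reactions are the aldehyde allylboration of 2-alkoxycarbonyl allylboronates that ends in α-methylene-γ-butyrolactones and the chiral phosphoric acid catalysed allylboration of aldehydes by allyl pinacol boronates, in which the acid hydrogen-bonds to a boronate oxygen. The lactone closes by 5-exo-trig acyl substitution: the boron-bound oxygen of 11 attacks the neighbouring ester carbon (O1–C2) and methoxide passes to boron. C4 is the only new stereocentre and requires attack on the Re face of the γ-carbon; since formaldehyde has no faces, the two competing chairs are mirror-image arrangements of the allyl unit that become diastereomeric only through the bound acid, whose triisopropylphenyl walls must tell the equatorial CH2Ar group and the ester apart. With the CH2Ar group trans to CH2B, 9 is of the (E)-crotyl type, and the chair this acid favours with such boronates would give (R) at C4. What is untested is enantiocontrol with formaldehyde as acceptor, whose second C–H offers the acid a binding mode that other aldehydes lack, and with a weakly nucleophilic, ester-bearing allylboronate. The step needs γ-selectivity, which the cyclic transition state enforces, and a single alkene geometry in 9, because the E and Z isomers would present opposite faces in the same chair. The low nucleophilicity of 9 should keep the uncatalysed background slow at low temperature, and the catalytic p-TsOH at the end completes lactonisation of any open hydroxy ester.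

Step 7
Reactants: 13 4-bromo-2-methoxyphenol
Product: 14 1-(benzyloxy)-4-bromo-2-methoxybenzene
Conditions: BnBr, K2CO3, DMF, rt
Reagents that add atoms: benzyl bromide, BrCc1ccccc1
Why: Williamson ether synthesis on the phenoxide; the aryl bromide is inert.

Step 8
Reactants: 14 1-(benzyloxy)-4-bromo-2-methoxybenzene
Product: 15 [4-(benzyloxy)-3-methoxyphenyl]magnesium bromide (THF solution, titrated)
Conditions: Mg, I2 (cat.), THF, reflux
Reagents that add atoms: magnesium, [Mg]
Why: Grignard formation by magnesium insertion into an aryl bromide; the ethers are inert.

Step 9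
Reactants: 12 (R)-4-[3-(benzyloxy)-4-methoxybenzyl]-3-methylenedihydrofuran-2(3H)-one; 15 [4-(benzyloxy)-3-methoxyphenyl]magnesium bromide
Product: 17 (3RS,4R)-3-[4-(benzyloxy)-3-methoxybenzyl]-4-[3-(benzyloxy)-4-methoxybenzyl]dihydrofuran-2(3H)-one, via silyl ketene acetal 16 (not isolated)
Conditions: CuI (10 mol%), Me3SiCl, THF, −78 to −40 °C; then 1 M HCl, rt
Reagents that add atoms: none
Why: Copper-catalysed conjugate addition of an aryl Grignard reagent to an α-methylene lactone; Me3SiCl traps the enolate as 16 and so suppresses Michael oligomerisation. Hydrolysis protonates C3 without control, which does not matter because step 10 equilibrates it, and arylation at low temperature removes the allylic C4–H before any base can isomerise the exocyclic alkene.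

Step 10
Reactants: 17 (3RS,4R)-3-[4-(benzyloxy)-3-methoxybenzyl]-4-[3-(benzyloxy)-4-methoxybenzyl]dihydrofuran-2(3H)-one
Product: 18 (3R,4R)-3-[4-(benzyloxy)-3-methoxybenzyl]-4-[3-(benzyloxy)-4-methoxybenzyl]dihydrofuran-2(3H)-one
Conditions: DBU, toluene, 80 °C
Reagents that add atoms: none
Why: Base-mediated epimerisation at C3, α to the lactone carbonyl, under thermodynamic control; the trans arrangement of the vicinal benzyl arms is favoured and fixes C3 as R relative to the secure C4, whose hydrogen is not acidic.

Step 11
Reactants: 18 (3R,4R)-3-[4-(benzyloxy)-3-methoxybenzyl]-4-[3-(benzyloxy)-4-methoxybenzyl]dihydrofuran-2(3H)-one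
Product: 19 (3R,4R)-3-(4-hydroxy-3-methoxybenzyl)-4-(3-hydroxy-4-methoxybenzyl)dihydrofuran-2(3H)-one
Conditions: H2 (1 atm), 10% Pd/C, EtOAc–EtOH, rt
Reagents that add atoms: none
Why: Hydrogenolysis of both aryl benzyl ethers under neutral conditions; the lactone, the methyl ethers and both stereocentres are untouched.

## Compound list

1 | isovanillin (3-hydroxy-4-methoxybenzaldehyde) | COc1ccc(C=O)cc1O | starting material
2 | 3-(benzyloxy)-4-methoxybenzaldehyde | COc1ccc(C=O)cc1OCc1ccccc1 | intermediate
3 | [3-(benzyloxy)-4-methoxyphenyl]methanol | COc1ccc(CO)cc1OCc1ccccc1 | intermediate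
4 | 2-(benzyloxy)-4-(bromomethyl)-1-methoxybenzene | COc1ccc(CBr)cc1OCc1ccccc1 | intermediate
5 | methyl propiolate | C#CC(=O)OC | starting material
6 | methyl 4-[3-(benzyloxy)-4-methoxyphenyl]but-2-ynoate | COC(=O)C#CCc1ccc(OC)c(OCc2ccccc2)c1 | intermediate
7 | 2-(iodomethyl)-4,4,5,5-tetramethyl-1,3,2-dioxaborolane | ICB1OC(C)(C)C(C)(C)O1 | starting material
8 | methyl (E)-4-[3-(benzyloxy)-4-methoxyphenyl]-2-(diisobutylalumanyl)but-2-enoate | COC(=O)/C([Al](CC(C)C)CC(C)C)=C\Cc1ccc(OC)c(OCc2ccccc2)c1 | intermediate
9 | methyl (Z)-4-[3-(benzyloxy)-4-methoxyphenyl]-2-[(4,4,5,5-tetramethyl-1,3,2-dioxaborolan-2-yl)methyl]but-2-enoate | COC(=O)/C(CB1OC(C)(C)C(C)(C)O1)=C\Cc1ccc(OC)c(OCc2ccccc2)c1 | intermediate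
10 | formaldehyde | C=O | starting material
11 | methyl 2-[(2R)-1-[3-(benzyloxy)-4-methoxyphenyl]-3-[(4,4,5,5-tetramethyl-1,3,2-dioxaborolan-2-yl)oxy]propan-2-yl]prop-2-enoate | COC(=O)C(=C)[C@H](COB1OC(C)(C)C(C)(C)O1)Cc1ccc(OC)c(OCc2ccccc2)c1 | intermediate
12 | (R)-4-[3-(benzyloxy)-4-methoxybenzyl]-3-methylenedihydrofuran-2(3H)-one | COc1ccc(C[C@H]2COC(=O)C2=C)cc1OCc1ccccc1 | intermediate
13 | 4-bromo-2-methoxyphenol | COc1cc(Br)ccc1O | starting material
14 | 1-(benzyloxy)-4-bromo-2-methoxybenzene | COc1cc(Br)ccc1OCc1ccccc1 | intermediate
15 | [4-(benzyloxy)-3-methoxyphenyl]magnesium bromide | COc1cc([Mg]Br)ccc1OCc1ccccc1 | intermediate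
16 | {[(4R)-3-[4-(benzyloxy)-3-methoxybenzyl]-4-[3-(benzyloxy)-4-methoxybenzyl]-4,5-dihydrofuran-2-yl]oxy}trimethylsilane | COc1ccc(C[C@H]2COC(O[Si](C)(C)C)=C2Cc2ccc(OCc3ccccc3)c(OC)c2)cc1OCc1ccccc1 | intermediate
17 | (3RS,4R)-3-[4-(benzyloxy)-3-methoxybenzyl]-4-[3-(benzyloxy)-4-methoxybenzyl]dihydrofuran-2(3H)-one (C3 epimers) | COc1ccc(C[C@H]2COC(=O)C2Cc2ccc(OCc3ccccc3)c(OC)c2)cc1OCc1ccccc1 | intermediate
18 | (3R,4R)-3-[4-(benzyloxy)-3-methoxybenzyl]-4-[3-(benzyloxy)-4-methoxybenzyl]dihydrofuran-2(3H)-one | COc1ccc(C[C@H]2COC(=O)[C@@H]2Cc2ccc(OCc3ccccc3)c(OC)c2)cc1OCc1ccccc1 | intermediate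
19 | (3R,4R)-3-(4-hydroxy-3-methoxybenzyl)-4-(3-hydroxy-4-methoxybenzyl)dihydrofuran-2(3H)-one | COc1ccc(C[C@H]2COC(=O)[C@@H]2Cc2ccc(O)c(OC)c2)cc1O | target

## Step count and risk

Total steps: 11. Longest linear sequence: 9 steps (steps 1–6, 9, 10, 11 from isovanillin); the two-step arene branch (steps 7–8) joins at step 9.

**Step 6 (key step, proposed new method).**
- What may go wrong: poor facial selectivity at the γ-carbon. Formaldehyde carries no substituent to orient the chair and has two C–H bonds for the acid to bind, so two acid-bound chairs of opposite sense may compete. The catalysed reaction may also be slow with the electron-poor allyl unit and lose ground to the background or to formaldehyde oligomerisation.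
- Adjustments inside the strategy: a more acidic N-triflyl phosphoramide of the same binaphthyl, or a chiral diol on boron in place of pinacol.
- Fallback by known chemistry, from aldehyde 2 back to 18:
  - Stobbe condensation of 2 with dimethyl succinate (NaOMe, MeOH, reflux) gives (E)-4-[3-(benzyloxy)-4-methoxyphenyl]-3-(methoxycarbonyl)but-3-enoic acid F1.
  - Asymmetric hydrogenation with Rh(cod)2BF4 (monovalent rhodium) and the Et-DuPhos antipode that delivers the R acid gives (3R)-4-[3-(benzyloxy)-4-methoxyphenyl]-3-(methoxycarbonyl)butanoic acid F2. The benzyl ether survives homogeneous rhodium.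
  - Reduction of the ester of the potassium carboxylate with Ca(BH4)2 (from CaCl2 and NaBH4, EtOH) and acidification close (R)-4-[3-(benzyloxy)-4-methoxybenzyl]dihydrofuran-2(3H)-one F3.
  - The lithium enolate of F3 (LiN(SiMe3)2, THF, −78 °C) is alkylated anti to the C4 arm with 1-(benzyloxy)-4-(bromomethyl)-2-methoxybenzene F4, made from commercial [4-(benzyloxy)-3-methoxyphenyl]methanol and PBr3. This gives 18 directly and bypasses steps 9 and 10.

**Step 5.**
- What may go wrong: competing 1,2-reduction of the ester, incomplete C-alkylation of the aluminium species, and leakage of alkene geometry through an aluminium allenolate. Any geometric leakage turns into loss of enantiopurity in step 6, and the doubly activated CH2 may be deprotonated.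
- Fallback, from 6 back to 9:
  - Syn-hydrostannation of 6 with Bu3SnH under Pd(PPh3)4 (zerovalent palladium) places tin α to the ester and gives methyl (E)-4-[3-(benzyloxy)-4-methoxyphenyl]-2-(tributylstannyl)but-2-enoate F5.
  - I2 in CH2Cl2 at 0 °C exchanges tin for iodine with retention and gives methyl (E)-4-[3-(benzyloxy)-4-methoxyphenyl]-2-iodobut-2-enoate F6.
  - Negishi coupling of F6 with iodo[(4,4,5,5-tetramethyl-1,3,2-dioxaborolan-2-yl)methyl]zinc F7, prepared from 7 and zinc dust in THF, under Pd(PPh3)4 gives 9 with the same geometry.

**Step 4.**
- What may go wrong: base-induced propargyl-to-allenyl isomerisation of the product, conjugate addition of iodide or carbonate to the propiolate, and homocoupling of the benzylic bromide.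
- Fallback, from 4 back to 6: copper-catalysed coupling of 4 with ethynylmagnesium bromide (CuBr, THF) gives 2-(benzyloxy)-1-methoxy-4-(prop-2-yn-1-yl)benzene F8. Deprotonation of the terminal alkyne with n-BuLi at −78 °C and acylation with methyl chloroformate give 6. The ester is introduced last, so the acidic CH2 never meets a base in its doubly activated form.

**Step 9.**
- What may go wrong: Michael oligomerisation of the enolate with unreacted 12, 1,2-addition of the Grignard reagent to the lactone carbonyl, and base-induced migration of the exocyclic double bond into the ring, which would erase C4.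
- Fallback, from 12 back to 17: rhodium-catalysed conjugate addition of commercial [4-(benzyloxy)-3-methoxyphenyl]boronic acid with [Rh(cod)OH]2 (monovalent rhodium) in dioxane–H2O at 50 °C. The aryl rhodium species adds across the exocyclic alkene and the rhodium enolate is protonated by water. This is the Hayashi–Miyaura reaction type under nearly neutral conditions, and it makes no compound outside the list (F0).

## Further compounds

F1 | step 6 | (E)-4-[3-(benzyloxy)-4-methoxyphenyl]-3-(methoxycarbonyl)but-3-enoic acid | COC(=O)/C(CC(=O)O)=C/c1ccc(OC)c(OCc2ccccc2)c1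
F2 | step 6 | (3R)-4-[3-(benzyloxy)-4-methoxyphenyl]-3-(methoxycarbonyl)butanoic acid | COC(=O)[C@@H](CC(=O)O)Cc1ccc(OC)c(OCc2ccccc2)c1
F3 | step 6 | (R)-4-[3-(benzyloxy)-4-methoxybenzyl]dihydrofuran-2(3H)-one | COc1ccc(C[C@H]2COC(=O)C2)cc1OCc1ccccc1
F4 | step 6 | 1-(benzyloxy)-4-(bromomethyl)-2-methoxybenzene | COc1cc(CBr)ccc1OCc1ccccc1
F5 | step 5 | methyl (E)-4-[3-(benzyloxy)-4-methoxyphenyl]-2-(tributylstannyl)but-2-enoate | COC(=O)/C([Sn](CCCC)(CCCC)CCCC)=C\Cc1ccc(OC)c(OCc2ccccc2)c1
F6 | step 5 | methyl (E)-4-[3-(benzyloxy)-4-methoxyphenyl]-2-iodobut-2-enoate | COC(=O)/C(I)=C\Cc1ccc(OC)c(OCc2ccccc2)c1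
F7 | step 5 | iodo[(4,4,5,5-tetramethyl-1,3,2-dioxaborolan-2-yl)methyl]zinc | I[Zn]CB1OC(C)(C)C(C)(C)O1
F8 | step 4 | 2-(benzyloxy)-1-methoxy-4-(prop-2-yn-1-yl)benzene | C#CCc1ccc(OC)c(OCc2ccccc2)c1
F0 | step 9 | none | none
A1 | alternative 1 | (Z)-3-[4-methoxy-3-(triisopropylsilyloxy)phenyl]prop-2-en-1-yl diazoacetate | COc1ccc(/C=C\COC(=O)C=[N+]=[N-])cc1O[Si](C(C)C)(C(C)C)C(C)C
A2 | alternative 1 | (1S,5R,6S)-6-[4-methoxy-3-(triisopropylsilyloxy)phenyl]-3-oxabicyclo[3.1.0]hexan-2-one | COc1ccc([C@H]3[C@H]2COC(=O)[C@H]23)cc1O[Si](C(C)C)(C(C)C)C(C)C
A3 | alternative 1 | (R)-4-[4-methoxy-3-(triisopropylsilyloxy)benzyl]dihydrofuran-2(3H)-one | COc1ccc(C[C@H]2COC(=O)C2)cc1O[Si](C(C)C)(C(C)C)C(C)C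
A4 | alternative 2 | (R,E)-2-[3-(benzyloxy)-4-methoxybenzyl]-4-[4-(benzyloxy)-3-methoxyphenyl]but-3-en-1-ol | OC[C@H](Cc1ccc(OC)c(OCc2ccccc2)c1)/C=C/c1ccc(OCc2ccccc2)c(OC)c1
A5 | alternative 2 | (3R,4R)-3-[4-(benzyloxy)-3-methoxybenzyl]-4-[3-(benzyloxy)-4-methoxybenzyl]tetrahydrofuran-2-ol (anomers) | COc1ccc(C[C@H]2COC(O)[C@@H]2Cc2ccc(OCc3ccccc3)c(OC)c2)cc1OCc1ccccc1
A6 | alternative 3 | (4R,5R)-2-[(benzyloxy)methyl]-4,5-dicyclohexyl-1,3,2-dioxaborolane | C(OCc1ccccc1)B1O[C@H](C2CCCCC2)[C@@H](C2CCCCC2)O1
A7 | alternative 3 | [3-(benzyloxy)-4-methoxybenzyl]magnesium chloride | COc1ccc(C[Mg]Cl)cc1OCc1ccccc1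
A8 | alternative 3 | (4R,5R)-2-[(2S)-1-(benzyloxy)-3-[3-(benzyloxy)-4-methoxyphenyl]propan-2-yl]-4,5-dicyclohexyl-1,3,2-dioxaborolane | COc1ccc(C[C@H](B2O[C@H](C3CCCCC3)[C@@H](C3CCCCC3)O2)COCc2ccccc2)cc1OCc1ccccc1
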